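**Plan**

- Numbering: ring A is C1–C6 (butanoyl on C1, bridge CH2 on C5); ring B is C1'–C6' (bridge on C1', butanoyl on C3', OMe on C6').
- Retrosynthesis: the two aryl–acyl bonds (C1 and C3') and the O-benzyl groups are cut first. Ring B is then opened at C1'–C2' and C5'–C6' into a 1-methoxyalkyne that carries ring A (supplying C1' and C6') and 3-(benzyloxy)-2-methylcyclobut-2-enone (supplying C2'–C5'). Finally the CH2–C(sp) bond of the alkyne and the four-membered ring (ethoxyacetylene plus methylketene) are cut.
- Forward: ring A is bought as 2-methylphloroglucinol and carried in five steps to the ynol ether, and the cyclobutenone is made in three. Ring B is then closed in one thermal cascade, and hydrogenolysis followed by twofold Friedel–Crafts butanoylation completes the target.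
- Enabling feature: of the three oxygens of ring B only the one on C6' is methylated, and C6' lies between the CH2-bearing C1' and the CH3-bearing C5', 1,3 to both hydroxylated carbons C2' and C4'. A benzannulation writes exactly this order when the OMe carbon comes from an ynol ether and C4'/C5' from a 2-methyl-3-alkoxycyclobutenone.
- Stereochemistry: the target has no stereocentre, so none is set. The stereocentres of the racemic intermediates 12 and 16 are erased by enolisation and aromatisation.

Key step: step 9

Remark: SMILES carry no stereodescriptors except the double-bond geometry of 17, which is the geometry required for ring closure.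

**Route**

Step 1
Reactants: 1 2-methylphloroglucinol
Product: 2 2,4,6-trihydroxy-3-methylbenzaldehyde
Conditions: POCl3, DMF, EtOAc, 0 °C → rt; then H2O, 50 °C
Reagents that add atoms: N,N-dimethylformamide CN(C)C=O; water O
Why: Vilsmeier–Haack formylation of the phloroglucinol nucleus at one of its two equivalent free carbons should stop at the mono-aldehyde because the iminium salt deactivates the ring, and aqueous hydrolysis then frees the formyl group.

Step 2
Reactants: 2 2,4,6-trihydroxy-3-methylbenzaldehyde
Product: 3 2,4,6-tris(benzyloxy)-3-methylbenzaldehyde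
Conditions: BnBr (3.5 equiv), K2CO3, DMF, 60 °C
Reagents that add atoms: benzyl bromide BrCc1ccccc1
Why: Williamson O-benzylation of a formylphloroglucinol is standard, the acyl group suppressing the C-benzylation that troubles unsubstituted phloroglucinols, and excess BnBr with heating should also cap the two hydrogen-bonded ortho hydroxyls.

Step 3
Reactants: 3 2,4,6-tris(benzyloxy)-3-methylbenzaldehyde
Product: 4 [2,4,6-tris(benzyloxy)-3-methylphenyl]methanol
Conditions: NaBH4, THF/MeOH, 0 °C
Reagents that add atoms: none
Why: Borohydride reduction of the aryl aldehyde should give the benzylic alcohol cleanly, the benzyl ethers being inert to hydride.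

Step 4
Reactants: 4 [2,4,6-tris(benzyloxy)-3-methylphenyl]methanol
Product: 5 1,3,5-tris(benzyloxy)-2-(chloromethyl)-4-methylbenzene
Conditions: MsCl, Et3N, CH2Cl2, −20 → 0 °C; cold NaHCO3 wash; used at once
Reagents that add atoms: methanesulfonyl chloride CS(=O)(=O)Cl
Why: Mesylation of a strongly donor-substituted benzylic alcohol collapses in the flask to the benzylic chloride under non-acidic conditions, the usual entry to labile alkoxybenzyl chlorides, and the crude chloride is kept cold and not stored so that ionisation and self-condensation are forestalled.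

Step 5
Reactants: 5 1,3,5-tris(benzyloxy)-2-(chloromethyl)-4-methylbenzene; 6 chloroacetaldehyde dimethyl acetal
Product: 8 1,3,5-tris(benzyloxy)-2-(3-methoxyprop-2-yn-1-yl)-4-methylbenzene, via lithium methoxyacetylide 7 (not isolated)
Conditions: 6, LiNEt2 (3 equiv per 6, from Et2NH and n-BuLi), THF, 0 °C; then 5 (0.5 equiv), DMPU, −78 → 0 °C; cold NH4Cl quench; Et3N-deactivated silica
Reagents that add atoms: none
Why: Lithium diethylamide removes methanol and HCl from the chloroacetal to give lithium methoxyacetylide, whose SN2 alkylation with benzylic and allylic halides in THF with a dipolar cosolvent is the standard route to 1-methoxy-1-alkynes, the twofold excess of acetylide letting it outrun diethylamine and the cold quench guarding against propargyl-to-allenyl isomerisation.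

Step 6
Reactants: 9 ethoxyacetylene; 10 propanoyl chloride
Product: 12 3-ethoxy-4-methylcyclobut-2-en-1-one (racemic), via methylketene 11 (not isolated)
Conditions: Et3N, Et2O, 0 °C → rt, slow addition of 10
Reagents that add atoms: none
Why: Methylketene formed by dehydrochlorination undergoes the known regioselective ketene–ynol ether [2+2] cycloaddition, its carbonyl carbon bonding to the unsubstituted alkyne carbon, so the methyl group lands on the sp3 ring carbon and the single stereocentre forms racemic and is erased in the next step.

Step 7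
Reactants: 12 3-ethoxy-4-methylcyclobut-2-en-1-one
Product: 13 3-hydroxy-2-methylcyclobut-2-en-1-one (enol form of 2-methylcyclobutane-1,3-dione)
Conditions: 1 M HCl (aq), THF, rt
Reagents that add atoms: water O
Why: Dilute-acid hydrolysis of the vinylogous ester is the known route to cyclobutane-1,3-diones, and the product should rest as the enol with its double bond toward the methyl-bearing carbon, which removes the stereocentre and makes the two oxygens equivalent.

Step 8
Reactants: 13 3-hydroxy-2-methylcyclobut-2-en-1-one
Product: 14 3-(benzyloxy)-2-methylcyclobut-2-en-1-one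
Conditions: BnOH, PPh3, DIAD, THF, 0 °C → rt
Reagents that add atoms: benzyl alcohol OCc1ccccc1
Why: Mitsunobu etherification of a strongly acidic cyclic 1,3-dione enol with a primary alcohol is an established way to vinylogous esters that favours O- over C-alkylation, and because the enolate is symmetric either oxygen gives the same 2-methyl-3-alkoxy isomer.

Step 9
Reactants: 8 1,3,5-tris(benzyloxy)-2-(3-methoxyprop-2-yn-1-yl)-4-methylbenzene; 14 3-(benzyloxy)-2-methylcyclobut-2-en-1-one
Product: 19 5-(benzyloxy)-3-methoxy-4-methyl-2-[2,4,6-tris(benzyloxy)-3-methylbenzyl]phenol, via vinylketene 15 (not isolated), via vinylcyclobutenone 16 (not isolated), via dienylketene 17 (not isolated), via cyclohexadienone 18 (not isolated)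
Conditions: 14 (1.5 equiv), toluene, 110 °C, sealed tube; then K2CO3, MeOH, rt
Reagents that add atoms: none
Why: Thermal 4π-electrocyclic opening of 14 should give vinylketene 15, whose carbonyl carbon is attacked by the nucleophilic, benzyl-bearing carbon of ynol ether 8 in a regioselective [2+2] cycloaddition that forms C1'–C2' and C5'–C6' and gives vinylcyclobutenone 16 (racemic; its quaternary centre is lost on aromatisation). A second 4π opening then gives dienylketene 17, and ring B closes by thermal disrotatory 6π-electrocyclisation (re-forming the C2'–C3' bond) to cyclohexadienone 18, which tautomerises to phenol 19. This is the Danheiser benzannulation, and its closest precedents are the reactions of alkyl-substituted cyclobutenones with 1-methoxy- and siloxyalkynes to give resorcinol monoethers, together with the ready opening and electrocyclisation of 3-alkoxy-4-vinylcyclobutenones. No stereocentre remains in the product. The selectivity needed is regiochemical: the polarisation of the ynol ether places OMe meta to the new OH and next to the methyl carbon, four-membered closure through the ketene α-carbon (not six-membered closure through the vinyl terminus) keeps the methyl para to OH, and a methoxy (not ethoxy) alkyne cannot lose ethylene by retro-ene reaction at this temperature. The short K2CO3/MeOH treatment should return any product that was O-acylated by the vinylketene.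

Step 10
Reactants: 19 5-(benzyloxy)-3-methoxy-4-methyl-2-[2,4,6-tris(benzyloxy)-3-methylbenzyl]phenol
Product: 20 2-[(2,4-dihydroxy-6-methoxy-5-methylphenyl)methyl]-4-methylbenzene-1,3,5-triol
Conditions: H2 (1 atm), 10% Pd/C, EtOAc/MeOH, rt; handled under argon
Reagents that add atoms: none
Why: Hydrogenolysis over palladium on carbon should cleave all four benzyl aryl ethers under neutral conditions while leaving the aryl methyl ether and the diarylmethane bridge intact.

Step 11
Reactants: 20 2-[(2,4-dihydroxy-6-methoxy-5-methylphenyl)methyl]-4-methylbenzene-1,3,5-triol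
Product: 21 margaspidin, 1-{3-[(3-butanoyl-2,4-dihydroxy-6-methoxy-5-methylphenyl)methyl]-2,4,6-trihydroxy-5-methylphenyl}butan-1-one
Conditions: butanoyl chloride (2.2 equiv), AlCl3, PhNO2/CH2Cl2, 0 → 40 °C; then ice/1 M HCl
Reagents that add atoms: butanoyl chloride CCCC(Cl)=O
Why: Friedel–Crafts C-acylation with an acid chloride and AlCl3 in nitrobenzene is the standard way to acylphloroglucinols, and since each ring has exactly one free carbon, flanked by two oxygens, the two butanoyl groups can only enter at C1 of ring A and C3' of ring B.

**Compound list**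

1 | 2-methylphloroglucinol (2-methylbenzene-1,3,5-triol) | Cc1c(O)cc(O)cc1O | starting material
2 | 2,4,6-trihydroxy-3-methylbenzaldehyde | Cc1c(O)cc(O)c(C=O)c1O | intermediate
3 | 2,4,6-tris(benzyloxy)-3-methylbenzaldehyde | Cc1c(OCc2ccccc2)cc(OCc2ccccc2)c(C=O)c1OCc1ccccc1 | intermediate
4 | [2,4,6-tris(benzyloxy)-3-methylphenyl]methanol | Cc1c(OCc2ccccc2)cc(OCc2ccccc2)c(CO)c1OCc1ccccc1 | intermediate
5 | 1,3,5-tris(benzyloxy)-2-(chloromethyl)-4-methylbenzene | Cc1c(OCc2ccccc2)cc(OCc2ccccc2)c(CCl)c1OCc1ccccc1 | intermediate
6 | chloroacetaldehyde dimethyl acetal (2-chloro-1,1-dimethoxyethane) | COC(CCl)OC | starting material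
7 | lithium methoxyacetylide | [Li+].[C-]#COC | intermediate (not isolated)
8 | 1,3,5-tris(benzyloxy)-2-(3-methoxyprop-2-yn-1-yl)-4-methylbenzene | COC#CCc1c(OCc2ccccc2)cc(OCc2ccccc2)c(C)c1OCc1ccccc1 | intermediate
9 | ethoxyacetylene | CCOC#C | starting material
10 | propanoyl chloride | CCC(Cl)=O | starting material
11 | methylketene (prop-1-en-1-one) | CC=C=O | intermediate (not isolated)
12 | 3-ethoxy-4-methylcyclobut-2-en-1-one (racemic) | CCOC1=CC(=O)C1C | intermediate
13 | 3-hydroxy-2-methylcyclobut-2-en-1-one | CC1=C(O)CC1=O | intermediate
14 | 3-(benzyloxy)-2-methylcyclobut-2-en-1-one | CC1=C(OCc2ccccc2)CC1=O | intermediate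
15 | 3-(benzyloxy)-2-methylbuta-1,3-dien-1-one (vinylketene) | C=C(OCc1ccccc1)C(C)=C=O | intermediate (not isolated)
16 | 4-[1-(benzyloxy)ethenyl]-3-methoxy-4-methyl-2-[2,4,6-tris(benzyloxy)-3-methylbenzyl]cyclobut-2-en-1-one (racemic) | O=C1C(Cc2c(OCc3ccccc3)cc(OCc3ccccc3)c(C)c2OCc2ccccc2)=C(OC)C1(C)C(=C)OCc1ccccc1 | intermediate (not isolated)
17 | (3E)-5-(benzyloxy)-3-methoxy-4-methyl-2-[2,4,6-tris(benzyloxy)-3-methylbenzyl]hexa-1,3,5-trien-1-one (ketene and vinyl groups cis) | O=C=C(Cc1c(OCc2ccccc2)cc(OCc2ccccc2)c(C)c1OCc1ccccc1)/C(OC)=C(\C(=C)OCc1ccccc1)C | intermediate (not isolated)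
18 | 5-(benzyloxy)-3-methoxy-4-methyl-2-[2,4,6-tris(benzyloxy)-3-methylbenzyl]cyclohexa-2,4-dien-1-one | O=C1CC(OCc2ccccc2)=C(C)C(OC)=C1Cc1c(OCc2ccccc2)cc(OCc2ccccc2)c(C)c1OCc1ccccc1 | intermediate (not isolated)
19 | 5-(benzyloxy)-3-methoxy-4-methyl-2-[2,4,6-tris(benzyloxy)-3-methylbenzyl]phenol | COc1c(C)c(OCc2ccccc2)cc(O)c1Cc1c(OCc2ccccc2)cc(OCc2ccccc2)c(C)c1OCc1ccccc1 | intermediate
20 | 2-[(2,4-dihydroxy-6-methoxy-5-methylphenyl)methyl]-4-methylbenzene-1,3,5-triol | COc1c(C)c(O)cc(O)c1Cc1c(O)cc(O)c(C)c1O | intermediate
21 | margaspidin | CCCC(=O)c1c(O)c(C)c(O)c(Cc2c(O)c(C(=O)CCC)c(O)c(C)c2OC)c1O | target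

**Step count**

Total: 11 steps. Longest linear sequence: 8 steps (steps 1, 2, 3, 4, 5, 9, 10, 11); the cyclobutenone branch (steps 6–8) joins at step 9.

**Steps most likely to fail**

1. Step 9. The push–pull (vinylogous ester) cyclobutenone may open too slowly, so that the ynol ether decays or oligomerises at the temperature needed. Part of the zwitterionic adduct may also close through the vinyl terminus to a six-membered ring, which would put the methyl group ortho to the hydroxyl. The fallback gives up the annulation and joins two finished rings; it sets out from 1 and comes back at 21. Friedel–Crafts acylation of 1 (butanoyl chloride, AlCl3, PhNO2) should give 1-(2,4,6-trihydroxy-3-methylphenyl)butan-1-one F1. Part of this is mono-O-methylated at the hydroxyl para to the ketone (Me2SO4, 1 equiv, K2CO3, acetone) to 1-(2,6-dihydroxy-4-methoxy-3-methylphenyl)butan-1-one F2. Condensation of equimolar F1 and F2 with aqueous formaldehyde in dilute NaOH at rt then links the one free carbon of each ring through a methylene group. This should give 21 beside the two symmetrical dimers, which are removed by chromatography.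

2. Step 5 (with the chloride from step 4). The benzylic chloride may ionise and undergo Friedel–Crafts self-condensation at the free ring carbon before the C–C bond forms. Diethylamine may be N-benzylated, or base may isomerise the propargylic product to the allene. The fallback replaces the halide by a storable electrophile; it sets out from 3 and comes back at 8. Reductive amination of 3 (Me2NH, NaBH(OAc)3, 1,2-dichloroethane) should give 1-[2,4,6-tris(benzyloxy)-3-methylphenyl]-N,N-dimethylmethanamine F3. Quaternisation (MeI, acetone) gives [2,4,6-tris(benzyloxy)-3-methylphenyl]-N,N,N-trimethylmethanaminium iodide F4, a crystalline salt of the kind used, as with gramine and ferrocenylmethyl salts, to benzylate carbon nucleophiles. Treatment of F4 with lithium methoxyacetylide 7 in THF/DMPU (0 °C → rt) should displace trimethylamine at the benzylic carbon and give 8.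

3. Step 11. AlCl3 may cleave or scramble the methylene bridge of the electron-rich diarylmethane (retro-Friedel–Crafts), and O-acylation or incomplete acylation of one ring may compete. The fallback installs both ketones through aryllithiums before deprotection, so that no Lewis acid meets the bridge; it sets out from 19 and comes back at 21. Benzylation of the phenol (BnBr, K2CO3, DMF) gives 1,3,5-tris(benzyloxy)-2-{[2,4-bis(benzyloxy)-6-methoxy-5-methylphenyl]methyl}-4-methylbenzene F5. NBS (2 equiv, CH2Cl2, 0 °C) should brominate the single free carbon of each ring to give 1,3,5-tris(benzyloxy)-2-{[2,4-bis(benzyloxy)-3-bromo-6-methoxy-5-methylphenyl]methyl}-6-bromo-4-methylbenzene F6. Twofold bromine–lithium exchange (n-BuLi, THF, −78 °C) and acylation with N-methoxy-N-methylbutanamide give 1-{2,4,6-tris(benzyloxy)-3-{[2,4-bis(benzyloxy)-3-butanoyl-6-methoxy-5-methylphenyl]methyl}-5-methylphenyl}butan-1-one F7. Hydrogenolysis (H2, Pd/C, EtOAc) then removes the five benzyl groups to give 21.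

**Further compounds**

F1 | step 9 | 1-(2,4,6-trihydroxy-3-methylphenyl)butan-1-one | CCCC(=O)c1c(O)cc(O)c(C)c1O
F2 | step 9 | 1-(2,6-dihydroxy-4-methoxy-3-methylphenyl)butan-1-one (aspidinol) | CCCC(=O)c1c(O)cc(OC)c(C)c1O
F3 | step 5 | 1-[2,4,6-tris(benzyloxy)-3-methylphenyl]-N,N-dimethylmethanamine | CN(C)Cc1c(OCc2ccccc2)cc(OCc2ccccc2)c(C)c1OCc1ccccc1
F4 | step 5 | [2,4,6-tris(benzyloxy)-3-methylphenyl]-N,N,N-trimethylmethanaminium iodide | C[N+](C)(C)Cc1c(OCc2ccccc2)cc(OCc2ccccc2)c(C)c1OCc1ccccc1.[I-]
F5 | step 11 | 1,3,5-tris(benzyloxy)-2-{[2,4-bis(benzyloxy)-6-methoxy-5-methylphenyl]methyl}-4-methylbenzene | COc1c(C)c(OCc2ccccc2)cc(OCc2ccccc2)c1Cc1c(OCc2ccccc2)cc(OCc2ccccc2)c(C)c1OCc1ccccc1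
F6 | step 11 | 1,3,5-tris(benzyloxy)-2-{[2,4-bis(benzyloxy)-3-bromo-6-methoxy-5-methylphenyl]methyl}-6-bromo-4-methylbenzene | COc1c(C)c(OCc2ccccc2)c(Br)c(OCc2ccccc2)c1Cc1c(OCc2ccccc2)c(Br)c(OCc2ccccc2)c(C)c1OCc1ccccc1
F7 | step 11 | 1-{2,4,6-tris(benzyloxy)-3-{[2,4-bis(benzyloxy)-3-butanoyl-6-methoxy-5-methylphenyl]methyl}-5-methylphenyl}butan-1-one | COc1c(C)c(OCc2ccccc2)c(C(=O)CCC)c(OCc2ccccc2)c1Cc1c(OCc2ccccc2)c(C(=O)CCC)c(OCc2ccccc2)c(C)c1OCc1ccccc1
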